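**Retrosynthetic overview**
1. The target comes from its 4'-O-methyl ether 11 by a final selective B-ring O-demethylation; the only stereocentre (C2, S) is bought in (2S)-hesperetin and never touched.
2. The flavone pyranone ring of 11 is opened to the 3,5-diarylisoxazole 9, a masked 1,3-diketone (N–O cleavage, MOM removal, cyclodehydration).
3. The diaryl ether C–O bond of 9 is cut into the 3'-OH of (2S)-hesperetin 7-methyl ether 8 and the isoxazolyl arylboronic acid 6 (Chan–Lam).
4. Isoxazole 6 comes from a nitrile oxide/alkyne [3+2] cycloaddition between 5 (from phloroglucinaldehyde 1 via 2 and 3) and (4-ethynylphenyl)boronic acid 4.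
5. Ring order: chromanone ring bought; isoxazole ring by cycloaddition; flavone pyranone ring by ring switch of the isoxazole.

Assumption: (2S)-hesperetin is bought as the single enantiomer (it is the aglycone of the citrus glycoside hesperidin, from which acid hydrolysis releases it).

**Route**

Step 1
Reactants: 1 2,4,6-trihydroxybenzaldehyde
Product: 2 2,4,6-tris(methoxymethoxy)benzaldehyde
Conditions: NaH (3.6 equiv), MOMCl (3.6 equiv), DMF, 0 °C → rt
Reagents that add atoms: chloromethyl methyl ether (MOMCl), COCCl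
Why: Williamson O-alkylation of all three phenoxides (NaH is needed for the chelated ortho OH groups) gives acetal protection that shields the phloroglucinol ring from the oxidant of step 3 and falls off in acid when the flavone is closed.

Step 2
Reactants: 2 2,4,6-tris(methoxymethoxy)benzaldehyde
Product: 3 (E)-2,4,6-tris(methoxymethoxy)benzaldehyde oxime
Conditions: NH2OH·HCl, NaOAc, EtOH–H2O, rt → 40 °C
Reagents that add atoms: hydroxylamine hydrochloride, Cl.NO
Why: Oxime condensation under acetate buffer, mild enough to leave the MOM acetals intact; the hindered aldoxime forms as the E isomer (geometry is lost in the next step anyway).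

Step 3
Reactants: 3 (E)-2,4,6-tris(methoxymethoxy)benzaldehyde oxime; 4 (4-ethynylphenyl)boronic acid
Product: 6 [4-[3-[2,4,6-tris(methoxymethoxy)phenyl]-1,2-oxazol-5-yl]phenyl]boronic acid, via nitrile oxide 5 (not isolated)
Conditions: PhI(OAc)2 (1.05 equiv), MeOH, 0 °C, 30 min; then 4 (1.1 equiv), 50 °C, 16 h
Reagents that add atoms: none
Why: Hypervalent-iodine dehydrogenation of the aldoxime gives nitrile oxide 5, whose two ortho substituents block furoxan dimerisation; Huisgen 1,3-dipolar cycloaddition with the terminal arylalkyne then gives the 3,5-diarylisoxazole with the usual regiochemistry (O on the aryl-bearing carbon), and the alkyne is added only after the oxidant is spent so the boronic acid survives.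

Step 4
Reactants: 7 (2S)-hesperetin [(2S)-5,7-dihydroxy-2-(3-hydroxy-4-methoxyphenyl)chroman-4-one]
Product: 8 (2S)-5-hydroxy-2-(3-hydroxy-4-methoxyphenyl)-7-methoxychroman-4-one (hesperetin 7-methyl ether)
Conditions: MeOH (1.2 equiv), PPh3, DIAD, THF, 0 °C → rt
Reagents that add atoms: methanol, CO
Why: Mitsunobu etherification alkylates only the most acidic phenol (7-OH, a vinylogous acid, pKa about 7.5; the 5-OH is chelated and the 3'-OH has pKa about 10) under neutral conditions, so the flavanone ring does not open and C2 stays S.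

Step 5
Reactants: 6 [4-[3-[2,4,6-tris(methoxymethoxy)phenyl]-1,2-oxazol-5-yl]phenyl]boronic acid; 8 (2S)-hesperetin 7-methyl ether
Product: 9 (2S)-5-hydroxy-7-methoxy-2-[4-methoxy-3-[4-[3-[2,4,6-tris(methoxymethoxy)phenyl]-1,2-oxazol-5-yl]phenoxy]phenyl]chroman-4-one
Conditions: 6 (2 equiv), Cu(OAc)2 (2 equiv), pyridine, 4 Å MS, CH2Cl2, dry air, rt, 48 h
Reagents that add atoms: none
Why: Chan–Lam oxidative C–O coupling arylates the only free non-chelated phenol (3'-OH) at room temperature with a weak base, so the base-sensitive (2S)-flavanone is not epimerised; the terminal alkyne is already consumed, so no Glaser coupling can occur.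

Step 6
Reactants: 9 (2S)-5-hydroxy-7-methoxy-2-[4-methoxy-3-[4-[3-[2,4,6-tris(methoxymethoxy)phenyl]-1,2-oxazol-5-yl]phenoxy]phenyl]chroman-4-one
Product: 11 (2S)-2-[3-[4-(5,7-dihydroxy-4-oxo-4H-chromen-2-yl)phenoxy]-4-methoxyphenyl]-5-hydroxy-7-methoxychroman-4-one, via amino-enone 10 (not isolated)
Conditions: Mo(CO)6 (1.2 equiv), MeCN–H2O 10:1, 80 °C, 3 h; then 3 M aq HCl–MeOH, 60 °C, 6 h
Reagents that add atoms: water, O
Why: Mo(CO)6 reductively cleaves the isoxazole N–O bond to the (Z)-β-amino enone 10 (a masked 1,3-diketone); methanolic HCl then removes the three MOM groups, hydrolyses the enamine and cyclodehydrates (phenol O onto the aroyl carbon) to the 4H-chromen-4-one, under neutral then acidic conditions that leave the flavanone C2 alone.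

Step 7
Reactants: 11 (2S)-2-[3-[4-(5,7-dihydroxy-4-oxo-4H-chromen-2-yl)phenoxy]-4-methoxyphenyl]-5-hydroxy-7-methoxychroman-4-one
Product: 12 (2S)-2-[3-[4-(5,7-dihydroxy-4-oxo-4H-chromen-2-yl)phenoxy]-4-hydroxyphenyl]-5-hydroxy-7-methoxychroman-4-one (target)
Conditions: BBr3 (6 equiv), CH2Cl2, −78 → 0 °C, HPLC control; MeOH then H2O quench
Reagents that add atoms: none
Why: Lewis-acid aryl methyl ether cleavage, in which the electron-rich anisole-type 4'-OMe should react well before the 7-OMe, a vinylogous ester para to the boron-chelated C4=O/5-O unit; the low-temperature acidic conditions are expected to keep C2 as S.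

**Compound list**
1 | 2,4,6-trihydroxybenzaldehyde | O=Cc1c(O)cc(O)cc1O | starting material
2 | 2,4,6-tris(methoxymethoxy)benzaldehyde | COCOc1cc(OCOC)c(C=O)c(OCOC)c1 | intermediate
3 | (E)-2,4,6-tris(methoxymethoxy)benzaldehyde oxime | COCOc1cc(OCOC)c(/C=N/O)c(OCOC)c1 | intermediate
4 | (4-ethynylphenyl)boronic acid | OB(O)c1ccc(C#C)cc1 | starting material
5 | 2,4,6-tris(methoxymethoxy)benzonitrile oxide | COCOc1cc(OCOC)c(C#[N+][O-])c(OCOC)c1 | intermediate (not isolated)
6 | [4-[3-[2,4,6-tris(methoxymethoxy)phenyl]-1,2-oxazol-5-yl]phenyl]boronic acid | COCOc1cc(OCOC)c(-c2cc(-c3ccc(B(O)O)cc3)on2)c(OCOC)c1 | intermediate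
7 | (2S)-hesperetin, (2S)-5,7-dihydroxy-2-(3-hydroxy-4-methoxyphenyl)chroman-4-one | Oc1cc(O)c2c(c1)O[C@H](c1ccc(OC)c(O)c1)CC2=O | starting material
8 | (2S)-5-hydroxy-2-(3-hydroxy-4-methoxyphenyl)-7-methoxychroman-4-one | COc1cc(O)c2c(c1)O[C@H](c1ccc(OC)c(O)c1)CC2=O | intermediate
9 | (2S)-5-hydroxy-7-methoxy-2-[4-methoxy-3-[4-[3-[2,4,6-tris(methoxymethoxy)phenyl]-1,2-oxazol-5-yl]phenoxy]phenyl]chroman-4-one | COc1cc(O)c2c(c1)O[C@H](c1ccc(OC)c(Oc3ccc(-c4cc(-c5c(OCOC)cc(OCOC)cc5OCOC)no4)cc3)c1)CC2=O | intermediate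
10 | (2S)-2-[3-[4-[(2Z)-3-amino-3-[2,4,6-tris(methoxymethoxy)phenyl]prop-2-enoyl]phenoxy]-4-methoxyphenyl]-5-hydroxy-7-methoxychroman-4-one | COc1cc(O)c2c(c1)O[C@H](c1ccc(OC)c(Oc3ccc(C(=O)/C=C(\N)c4c(OCOC)cc(OCOC)cc4OCOC)cc3)c1)CC2=O | intermediate (not isolated)
11 | (2S)-2-[3-[4-(5,7-dihydroxy-4-oxo-4H-chromen-2-yl)phenoxy]-4-methoxyphenyl]-5-hydroxy-7-methoxychroman-4-one | COc1cc(O)c2c(c1)O[C@H](c1ccc(OC)c(Oc3ccc(-c4cc(=O)c5c(O)cc(O)cc5o4)cc3)c1)CC2=O | intermediate
12 | (2S)-2-[3-[4-(5,7-dihydroxy-4-oxo-4H-chromen-2-yl)phenoxy]-4-hydroxyphenyl]-5-hydroxy-7-methoxychroman-4-one | COc1cc(O)c2c(c1)O[C@H](c1ccc(O)c(Oc3ccc(-c4cc(=O)c5c(O)cc(O)cc5o4)cc3)c1)CC2=O | target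

**Totals**
Total step count: 7. Longest linear sequence: 6 (steps 1, 2, 3, 5, 6, 7).

**Steps most likely to fail, with fallbacks**

Step 7. The 7-OMe may be cleaved together with the 4'-OMe, or the Lewis acid may stress the flavanone ring. The fallback sets out from 9 and comes back at 12. The MOM groups of 9 are first removed (3 M HCl, MeOH, 50 °C) to give (2S)-5-hydroxy-7-methoxy-2-[4-methoxy-3-[4-[3-(2,4,6-trihydroxyphenyl)-1,2-oxazol-5-yl]phenoxy]phenyl]chroman-4-one F1. Excess BBr3 (CH2Cl2, −78 °C → rt) then cleaves both methyl ethers on purpose to give (2S)-5,7-dihydroxy-2-[4-hydroxy-3-[4-[3-(2,4,6-trihydroxyphenyl)-1,2-oxazol-5-yl]phenoxy]phenyl]chroman-4-one F2. Because the flavone is still masked as the isoxazole, the flavanone 7-OH is the only vinylogous-acid phenol in F2 (pKa about 7.5 against 9 or more for the others). A pKa-controlled Mitsunobu methylation (MeOH, PPh3, DIAD, THF) therefore puts the methyl group back at that position only, giving (2S)-5-hydroxy-2-[4-hydroxy-3-[4-[3-(2,4,6-trihydroxyphenyl)-1,2-oxazol-5-yl]phenoxy]phenyl]-7-methoxychroman-4-one F3. Mo(CO)6 in MeCN–H2O followed by aqueous HCl, as in step 6, then passes through the (2S)-amino-enone of the free phenol F4 and closes the flavone to give 12.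

Step 5. The Chan–Lam coupling uses a valuable, heteroaryl-bearing boronic acid and an ortho-methoxy phenol, so low conversion is possible. The fallback sets out from 8 and comes back at 9, building the ether before the cycloaddition. Compound 8 is coupled under the same Cu(OAc)2/pyridine conditions with cheap [4-[(trimethylsilyl)ethynyl]phenyl]boronic acid in threefold excess (the silyl cap prevents Glaser coupling), giving (2S)-5-hydroxy-7-methoxy-2-[4-methoxy-3-[4-[(trimethylsilyl)ethynyl]phenoxy]phenyl]chroman-4-one F5. Buffered desilylation (TBAF, AcOH, THF, 0 °C) gives (2S)-2-[3-(4-ethynylphenoxy)-4-methoxyphenyl]-5-hydroxy-7-methoxychroman-4-one F6. Nitrile oxide 5, preformed from 3 with PhI(OAc)2 as in step 3, is then added to F6 at 50 °C to give 9.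

Step 3. The di-ortho-substituted nitrile oxide may add too slowly to the arylalkyne and decay on prolonged heating. The fallback sets out from 3 and comes back at 6. Nitrile oxide 5 is generated as before and trapped with the much more reactive styrene dipolarophile (4-vinylphenyl)boronic acid, giving racemic [4-[3-[2,4,6-tris(methoxymethoxy)phenyl]-4,5-dihydro-1,2-oxazol-5-yl]phenyl]boronic acid F7. Dehydrogenation with DDQ (dioxane, 80 °C) aromatises the isoxazoline, removing its stereocentre, and gives 6.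

**Further compounds**
F1 | step 7 | (2S)-5-hydroxy-7-methoxy-2-[4-methoxy-3-[4-[3-(2,4,6-trihydroxyphenyl)-1,2-oxazol-5-yl]phenoxy]phenyl]chroman-4-one | COc1cc(O)c2c(c1)O[C@H](c1ccc(OC)c(Oc3ccc(-c4cc(-c5c(O)cc(O)cc5O)no4)cc3)c1)CC2=O
F2 | step 7 | (2S)-5,7-dihydroxy-2-[4-hydroxy-3-[4-[3-(2,4,6-trihydroxyphenyl)-1,2-oxazol-5-yl]phenoxy]phenyl]chroman-4-one | Oc1cc(O)c2c(c1)O[C@H](c1ccc(O)c(Oc3ccc(-c4cc(-c5c(O)cc(O)cc5O)no4)cc3)c1)CC2=O
F3 | step 7 | (2S)-5-hydroxy-2-[4-hydroxy-3-[4-[3-(2,4,6-trihydroxyphenyl)-1,2-oxazol-5-yl]phenoxy]phenyl]-7-methoxychroman-4-one | COc1cc(O)c2c(c1)O[C@H](c1ccc(O)c(Oc3ccc(-c4cc(-c5c(O)cc(O)cc5O)no4)cc3)c1)CC2=O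
F4 | step 7 | (2S)-2-[3-[4-[(2Z)-3-amino-3-(2,4,6-trihydroxyphenyl)prop-2-enoyl]phenoxy]-4-hydroxyphenyl]-5-hydroxy-7-methoxychroman-4-one | COc1cc(O)c2c(c1)O[C@H](c1ccc(O)c(Oc3ccc(C(=O)/C=C(\N)c4c(O)cc(O)cc4O)cc3)c1)CC2=O
F5 | step 5 | (2S)-5-hydroxy-7-methoxy-2-[4-methoxy-3-[4-[(trimethylsilyl)ethynyl]phenoxy]phenyl]chroman-4-one | COc1cc(O)c2c(c1)O[C@H](c1ccc(OC)c(Oc3ccc(C#C[Si](C)(C)C)cc3)c1)CC2=O
F6 | step 5 | (2S)-2-[3-(4-ethynylphenoxy)-4-methoxyphenyl]-5-hydroxy-7-methoxychroman-4-one | COc1cc(O)c2c(c1)O[C@H](c1ccc(OC)c(Oc3ccc(C#C)cc3)c1)CC2=O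
F7 | step 3 | [4-[3-[2,4,6-tris(methoxymethoxy)phenyl]-4,5-dihydro-1,2-oxazol-5-yl]phenyl]boronic acid (racemic) | COCOc1cc(OCOC)c(C2=NOC(c3ccc(B(O)O)cc3)C2)c(OCOC)c1
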